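## Analysis of the target

The target is a trans-fused decalin carrying a two-carbon tether to a succinimide. Labdane-type numbering is used throughout: ring A = C1–C5 and C10, ring B = C5–C10, C17 = exocyclic methylene carbon on C8, C18/C19 = methyls on C4, C20 = methyl on C10, C11–C12 = tether, C13–C16 and N = succinimide.

There are seven stereocentres: C2 (S, equatorial chloride on the α face), C5 (S, H α), C6 (R, axial β-hydroxyl), C9 (S, H α, side chain equatorial), C10 (R, methyl β), C12 (S) and C13 (R). C5, C10 and C9 are contiguous, C10 is quaternary and sits beside quaternary C4, and C12/C13 form a syn-aldol pair remote from the rings.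

The 6β-hydroxyl is syn-axial to the methyls on C10 and C4 and is homoallylic to the 8(17)-alkene. The unit C6(OH)–C7H2–C8(=C17H2) in ring B is the retron of an intramolecular type 2 carbonyl-ene reaction of a C6 aldehyde with a C8 isopropenyl group. Opening C6–C7 in that way leaves a δ,ε-unsaturated aldehyde, C6(=O)–C5–C10–C9–C8=C7, which is the retron of an oxy-Cope rearrangement that forms C9–C10. This double retron, in which the C6–C7 bond is broken and then made again, is the feature the route exploits.

Sensitive groups are the secondary chloride (E2; vinylogous elimination in δ-chloro enal precursors), the exocyclic alkene (acid-induced migration into the ring), the β-hydroxy imide (retro-aldol, epimerisation at C13) and the imide N–H. The hard problems are the C2 chloride on an otherwise unfunctionalised methylene, the congested C9–C10 bond between a tertiary and a quaternary carbon, and the axial C6 alcohol. In the finished decalin a 2β-leaving group is axial, syn-axial to two methyls and anti-periplanar to axial hydrogens on C1 and C3, so elimination would compete with substitution. The chloride is therefore set while ring A is still monocyclic.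

## Retrosynthetic reasoning

**Succinimide (22 ⇒ 20).** The N–C16 bond is cut. The ring is closed last by attack of a primary carboxamide nitrogen on the auxiliary-bound carbonyl of 20, so the chiral auxiliary is the leaving group. The carboxamide is carried as a nitrile, which is inert in the aldol step and cannot lactonise onto the C12 hydroxyl before it is unmasked. The forward step needs neutral hydration (via amide 21) and a 5-exo acyl transfer.

**Side chain (20 ⇒ 15 + 18).** The C12–C13 bond is cut. C12 and C13 are a syn-aldol pair, so the boron enolate 19 of the N-acyloxazolidinone 18 and the aldehyde 15 set both centres under reagent control. The ring stereocentres are too far away to help or interfere.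

**Aldehyde (15 ⇒ 14).** Oxidation-state change only. The primary alcohol of 14 is distinguished from the axial C6 alcohol by steric access, so no protecting group is needed.

**Ring B and four stereocentres (14 ⇒ 13 ⇒ 12 ⇒ 11).** First the C6–C7 bond is cut (retro-ene) to give the monocyclic aldehyde 13. The ene reaction gives the axial C6 alcohol and the exocyclic alkene together, which no C–C disconnection elsewhere in ring B does. Then the C9–C10 bond of 13 is cut (retro oxy-Cope via enolate 12) and C6–C7 is re-formed on paper, leading to the dienol 11. Dienol 11 has one ring and two stereocentres (C2 and the C6 carbinol). The forward sequence has to relay the carbinol configuration to C10 and C9, then to C5 and back to C6.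

**Dienol (11 ⇒ 8 ⇒ 7).** The C8–C17 and C9–C11 bonds are cut: the terminal alkyne of 8 is carbometallated (methyl to C8, metal to C9) and the vinyl metal opens a two-carbon epoxide. This fixes the E geometry that the oxy-Cope chair needs. The C6–C7 bond of 8 comes from an enantioselective propargylation of the enal 7, the only stereo-determining event for the carbocyclic core apart from C2.

**Ring A (7 ⇒ 6 ⇒ 4 ⇒ 3 ⇒ 2 ⇒ 1).** C6 is attached by carbonylation of the vinyl triflate 6, made from ketone 4 via its only possible enolate 5. The chloride of 4 comes from the alcohol 3 by inversion, and 3 from the achiral enedione 1 by asymmetric transfer hydrogenation (to 2) and alkene hydrogenation. All nine carbons of ring A (C1–C5, C10, C18–C20) are already in 1, together with the oxygen whose position the chlorine takes.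

**Aldol partner (18 ⇒ 16 + 17).** N-Acylation of the auxiliary 16 with the acid 17.

## Alternatives that were turned down

Alternative 1: The textbook route cuts C12–C13 (aldol) and takes the decalin from the chiral-pool lactone (+)-sclareolide A1. The key forward step is a radical C–H chlorination of A1 at C2 to give 2α-chlorosclareolide A2, followed by lactone opening and dehydration toward C8=C17. A1 maps C1–C12 and the ring stereocentres well but brings no oxygen at C6. In A2, C6 is an unactivated methylene, and after lactone opening the allylic ring position is C7, not C6. Reaching the 6β-alcohol would need a multi-step detour through C7 oxidation and transposition on a substrate that already carries the chloride. The route that is short for 7-oxygenated congeners is therefore long for this one.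

Alternative 2: A chloride-bearing polyene bicyclisation of the acyclic trienyl allylsilane A3 would close rings A and B in one step to give the decalin A4, with C5, C9 and C10 set from the C2 chloride. It fails on C6: A4 has a plain CH2 there and no handle to oxidise it. An oxygen cannot be placed at C6 beforehand, because it would be allylic to the nucleophilic C5=C10 alkene (ionisation) or, as a ketone, would deactivate it. A C6 substituent would also prefer the equatorial (6α) position in the chair–chair transition state. In addition, initiation at C4 without a C3 oxygen and next to a C2 chloride has no clean initiator; an epoxide initiator leaves a C3 hydroxyl whose radical removal would expel the β-chlorine.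

Alternative 3: Semisynthesis from larixol A5. A5 already has a C6 oxygen, the 8(17)-alkene and the full carbon skeleton. Side-chain degradation through the methyl ketone A6 would reach the C12 aldehyde oxidation level, and C6 would be inverted by oxidation and reduction. It was turned down because C2 of A5 and A6 has no functional handle and a radical C–H chlorination is not compatible with two alkenes and allylic hydrogens. Masking the alkenes, removing four side-chain carbons and inverting C6 together cost more steps than building the ring.

Key step: step 8

Assumption: the absolute sense of the two catalyst-controlled steps (1 and 6) is assigned by analogy with aryl ketones and aryl aldehydes; if induction on these substrates is opposite, the enantiomeric catalyst is used.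

## Route

Step 1
Reactants: 1 2,6,6-trimethylcyclohex-2-ene-1,4-dione (ketoisophorone)
Product: 2 (R)-4-hydroxy-2,6,6-trimethylcyclohex-2-en-1-one
Conditions: RuCl(p-cymene)[(R,R)-TsDPEN] (0.5 mol %), KOH (1 mol %), i-PrOH, 25 °C
Reagents that add atoms: none
Why: Noyori asymmetric transfer hydrogenation; only the unhindered conjugated C4 carbonyl is accessible (the other carbonyl is flanked by a quaternary carbon and the methyl-bearing alkene carbon), and the enone π system takes the role of the aryl group in the catalyst model, so the (R)-carbinol should form; it becomes C2 of the target with oxygen on the β face.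

Step 2
Reactants: 2 (R)-4-hydroxy-2,6,6-trimethylcyclohex-2-en-1-one
Product: 3 (4S)-4-hydroxy-2,2,6-trimethylcyclohexan-1-one (both C6 epimers)
Conditions: H2 (1 atm), Pd/C (5 %), EtOAc, 0 °C to rt
Reagents that add atoms: none
Why: Heterogeneous hydrogenation of the conjugated C=C; the carbinol centre is untouched (the descriptor changes only through priorities) and the new methyl-bearing centre, formed as a mixture, is erased in step 4.

Step 3
Reactants: 3 (4S)-4-hydroxy-2,2,6-trimethylcyclohexan-1-one
Product: 4 (4R)-4-chloro-2,2,6-trimethylcyclohexan-1-one (both C6 epimers)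
Conditions: PPh3, CCl4, MeCN, 60 °C
Reagents that add atoms: carbon tetrachloride ClC(Cl)(Cl)Cl
Why: Appel reaction; SN2 displacement of the alkoxyphosphonium by chloride inverts the carbinol and puts chlorine on the α face (the future equatorial 2α-Cl) while the ring is still conformationally mobile, and the ketone has no β leaving group.

Step 4
Reactants: 4 (4R)-4-chloro-2,2,6-trimethylcyclohexan-1-one
Product: 6 (R)-4-chloro-2,6,6-trimethylcyclohex-1-en-1-yl trifluoromethanesulfonate, via potassium enolate 5 (not isolated)
Conditions: KN(SiMe3)2, THF, −78 °C; N-(5-chloropyridin-2-yl)bis(trifluoromethanesulfonyl)imide, −78 °C; aq. NH4Cl at −78 °C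
Reagents that add atoms: N-(5-chloropyridin-2-yl)bis(trifluoromethanesulfonyl)imide O=S(=O)(N(c1ccc(Cl)cn1)S(=O)(=O)C(F)(F)F)C(F)(F)F
Why: The ketone can enolise only toward the methine carbon (the other α carbon is quaternary), so a single tetrasubstituted enolate forms and is O-sulfonylated; at −78 °C the 3-exo alkylation of the enolate by the γ chloride should be too slow to compete.

Step 5
Reactants: 6 (R)-4-chloro-2,6,6-trimethylcyclohex-1-en-1-yl trifluoromethanesulfonate
Product: 7 (R)-4-chloro-2,6,6-trimethylcyclohex-1-ene-1-carbaldehyde
Conditions: Pd(PPh3)4 (5 mol %), CO (1 atm), Bu3SnH (slow addition), LiCl, THF, 50 °C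
Reagents that add atoms: carbon monoxide [C-]#[O+]
Why: Palladium-catalysed reductive carbonylation of a vinyl triflate (oxidative addition to zerovalent palladium, CO insertion, hydride transfer from tin) introduces C6; base-free conditions are used because 7 can lose HCl by vinylogous E1cB elimination.

Step 6
Reactants: 7 (R)-4-chloro-2,6,6-trimethylcyclohex-1-ene-1-carbaldehyde
Product: 8 (S)-1-[(R)-4-chloro-2,6,6-trimethylcyclohex-1-en-1-yl]but-3-yn-1-ol
Conditions: allenylboronic acid pinacol ester, (S)-TRIP [(S)-3,3'-bis(2,4,6-triisopropylphenyl)-1,1'-binaphthyl-2,2'-diyl hydrogen phosphate] (10 mol %), 4 Å MS, toluene, 0 °C to rt; aqueous work-up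
Reagents that add atoms: allenylboronic acid pinacol ester C=C=CB1OC(C)(C)C(C)(C)O1
Why: Chiral phosphoric acid catalysed propargylation of an aldehyde through a closed six-membered transition state (C6–C7 bond); the catalyst alone sets the carbinol because the C2 chloride is remote, and the (S) configuration is the one the oxy-Cope chair of step 8 requires.

Step 7
Reactants: 8 (S)-1-[(R)-4-chloro-2,6,6-trimethylcyclohex-1-en-1-yl]but-3-yn-1-ol
Product: 11 (1S,3E)-1-[(R)-4-chloro-2,6,6-trimethylcyclohex-1-en-1-yl]-3-methylhex-3-ene-1,6-diol, via alkenylalane 9 (not isolated), via lithium alanate 10 (not isolated)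
Conditions: AlMe3 (3.5 equiv), Cp2ZrCl2 (0.25 equiv), CH2Cl2, 0 °C to rt; volatiles removed; hexane–THF, n-BuLi, −78 to 0 °C; ethylene oxide, 0 °C to rt; aq. Rochelle salt
Reagents that add atoms: trimethylaluminium C[Al](C)C; ethylene oxide C1CO1
Why: Zirconium-catalysed syn carboalumination (Negishi) of the terminal alkyne places methyl (C17) on C8 and aluminium on C9, fixing the E trisubstituted alkene; the derived alanate opens the epoxide with retention of alkene geometry and adds C11–C12 as a 2-hydroxyethyl group.

Step 8
Reactants: 11 (1S,3E)-1-[(R)-4-chloro-2,6,6-trimethylcyclohex-1-en-1-yl]-3-methylhex-3-ene-1,6-diol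
Product: 14 decalin diol (2S,5S,6R,9S,10R; 2α-chloro-6β-hydroxy-9β-(2-hydroxyethyl)-4,4,10β-trimethyl-8-methylene-trans-decalin), via dipotassium enolate 12 (not isolated), via aldehyde 13 (not isolated)
Conditions: KH, 18-crown-6, THF, 0 °C to rt; AcOH, −78 °C; aqueous wash and solvent switch to CH2Cl2 (no purification); Me2AlCl (3 equiv), −78 to −40 °C
Reagents that add atoms: none
Why: The dipotassium alkoxide of 11 undergoes a charge-accelerated [3,3] shift (anionic oxy-Cope) through a chair in which the oxido group is equatorial, the E alkene places C11 equatorial and the ring methyl is axial; this breaks C6–C7, forms C9–C10 and gives enolate 12. The (S)-carbinol is relayed by 1,3-chirality transfer through that chair to the quaternary C10 (methyl β) and to C9 together, whereas the boat or the axial-oxido chair (1,3-diaxial to the C10 methyl) would give the other C9/C10 pair. Kinetic C-protonation at −78 °C is expected on the α face of C5, because in the ring A chair with equatorial chlorine the β face is flanked by the axial methyls on C4 and C10; this gives the trans aldehyde 13. Me2AlCl then promotes an intramolecular type 2 carbonyl-ene reaction in which C6 bonds again to C7, closing the six-membered ring B through a chair-like bicyclic transition state with the ene unit tethered at its central carbon C8, while a C17 hydrogen moves to oxygen and leaves the exocyclic C8=C17 bond. The concerted geometry needs the complexed carbonyl axial on the forming ring, which delivers the axial 6β-alcohol, and Me2AlCl scavenges protons so that chloride capture or alkene migration by a stepwise Prins path is suppressed. The closest known reaction types are anionic oxy-Cope rearrangements that create quaternary carbons, aluminium-promoted type 2 ene cyclisations of δ,ε-unsaturated aldehydes to axial 3-methylenecyclohexanols, and tandem oxy-Cope/ene sequences. The selectivities needed are chair over boat, α-face protonation and ene over Prins; the equatorial C2 chloride anchors the ring A chair so that the C5 formyl and C10–C9 bonds are diequatorial, which secures the trans ring fusion.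

Step 9
Reactants: 14 decalin diol
Product: 15 aldehyde (2α-chloro-6β-hydroxy-4,4,10β-trimethyl-8-methylene-9β-(2-oxoethyl)-trans-decalin)
Conditions: 2,2,6,6-tetramethylpiperidin-1-oxyl (TEMPO, 10 mol %), PhI(OAc)2, CH2Cl2, rt
Reagents that add atoms: none
Why: Oxoammonium-mediated oxidation is selective for the unhindered primary alcohol; the axial 6β-hydroxyl, syn to two methyl groups, is too hindered to react.

Step 10
Reactants: 16 (R)-4-benzyloxazolidin-2-one; 17 3-cyanopropanoic acid
Product: 18 (R)-4-benzyl-3-(3-cyanopropanoyl)oxazolidin-2-one
Conditions: DCC, 4-(dimethylamino)pyridine (10 mol %), CH2Cl2, 0 °C to rt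
Reagents that add atoms: none
Why: Carbodiimide-mediated N-acylation of the oxazolidinone with 4-(dimethylamino)pyridine as acyl-transfer catalyst.

Step 11
Reactants: 15 aldehyde; 18 (R)-4-benzyl-3-(3-cyanopropanoyl)oxazolidin-2-one
Product: 20 aldol adduct (R)-4-benzyl-3-[(2R,3S)-2-(cyanomethyl)-3-hydroxy-4-(decalin-9-yl)butanoyl]oxazolidin-2-one, via boron enolate 19 (not isolated)
Conditions: 18 (2 equiv), Bu2BOTf, i-Pr2NEt, CH2Cl2, −78 to 0 °C; 15, −78 to 0 °C; pH 7 buffer, MeOH, H2O2, 0 °C
Reagents that add atoms: none
Why: Evans syn aldol; the Z boron enolate reacts through a Zimmerman–Traxler chair on the face away from the benzyl group, which with the (R) auxiliary should give (12S,13R); the nitrile is inert, and the hindered 6β-hydroxyl is tolerated by excess enolate and the oxidative work-up.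

Step 12
Reactants: 20 aldol adduct
Product: 22 haterumaimide F, via primary amide 21 (not isolated)
Conditions: [PtH{(PMe2O)2H}(PMe2OH)] (5 mol %), EtOH–H2O (4:1), 80 °C; then Et3N (cat.), rt
Reagents that add atoms: water O
Why: Platinum-catalysed hydration turns the nitrile into a primary carboxamide under neutral conditions; its nitrogen then attacks the activated N-acyloxazolidinone carbonyl (5-exo-trig), expelling the auxiliary and closing the succinimide without a base strong enough for retro-aldol or C13 epimerisation.

## Compound list

1 | 2,6,6-trimethylcyclohex-2-ene-1,4-dione (ketoisophorone) | CC1=CC(=O)CC(C)(C)C1=O | starting material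
2 | (R)-4-hydroxy-2,6,6-trimethylcyclohex-2-en-1-one | CC1=C[C@H](O)CC(C)(C)C1=O | intermediate
3 | (4S)-4-hydroxy-2,2,6-trimethylcyclohexan-1-one (both C6 epimers) | CC1C(=O)C(C)(C)C[C@@H](O)C1 | intermediate
4 | (4R)-4-chloro-2,2,6-trimethylcyclohexan-1-one (both C6 epimers) | CC1C(=O)C(C)(C)C[C@H](Cl)C1 | intermediate
5 | potassium (R)-4-chloro-2,6,6-trimethylcyclohex-1-en-1-olate | [K+].CC1=C([O-])C(C)(C)C[C@H](Cl)C1 | intermediate
6 | (R)-4-chloro-2,6,6-trimethylcyclohex-1-en-1-yl trifluoromethanesulfonate | CC1=C(OS(=O)(=O)C(F)(F)F)C(C)(C)C[C@H](Cl)C1 | intermediate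
7 | (R)-4-chloro-2,6,6-trimethylcyclohex-1-ene-1-carbaldehyde | CC1=C(C=O)C(C)(C)C[C@H](Cl)C1 | intermediate
8 | (S)-1-[(R)-4-chloro-2,6,6-trimethylcyclohex-1-en-1-yl]but-3-yn-1-ol | CC1=C([C@@H](O)CC#C)C(C)(C)C[C@H](Cl)C1 | intermediate
9 | alkenylalane (E-alkenyl dimethylalane of 8, hydroxyl as dimethylaluminium alkoxide) | CC1=C([C@@H](O[Al](C)C)C/C(C)=C/[Al](C)C)C(C)(C)C[C@H](Cl)C1 | intermediate
10 | lithium alanate (n-butyl ate complex of 9) | [Li+].CC1=C([C@@H](O[Al](C)C)C/C(C)=C/[Al-](C)(C)CCCC)C(C)(C)C[C@H](Cl)C1 | intermediate
11 | (1S,3E)-1-[(R)-4-chloro-2,6,6-trimethylcyclohex-1-en-1-yl]-3-methylhex-3-ene-1,6-diol | CC1=C([C@@H](O)C/C(C)=C/CCO)C(C)(C)C[C@H](Cl)C1 | intermediate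
12 | dipotassium enolate (aldehyde enolate at C5=C6, alkoxide at C12; C10 methyl β, C9-H α, 2α-Cl) | [K+].[K+].[O-]C=C1C(C)(C)C[C@H](Cl)C[C@]1(C)[C@H](C(C)=C)CC[O-] | intermediate
13 | trans aldehyde: 4-chloro-2-(5-hydroxy-2-methylpent-1-en-3-yl)-2,6,6-trimethylcyclohexane-1-carbaldehyde (labdane numbering: 2α-Cl, 5α-H, 9α-H, 10β-CH3) | O=C[C@H]1C(C)(C)C[C@H](Cl)C[C@]1(C)[C@H](C(C)=C)CCO | intermediate
14 | decalin diol (2S,5S,6R,9S,10R): 2α-chloro-6β-hydroxy-9β-(2-hydroxyethyl)-4,4,10β-trimethyl-8-methylene-trans-decalin | C=C1C[C@@H](O)[C@H]2C(C)(C)C[C@H](Cl)C[C@]2(C)[C@H]1CCO | intermediate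
15 | aldehyde: 2α-chloro-6β-hydroxy-4,4,10β-trimethyl-8-methylene-9β-(2-oxoethyl)-trans-decalin | C=C1C[C@@H](O)[C@H]2C(C)(C)C[C@H](Cl)C[C@]2(C)[C@H]1CC=O | intermediate
16 | (R)-4-benzyloxazolidin-2-one | O=C1OC[C@@H](Cc2ccccc2)N1 | starting material
17 | 3-cyanopropanoic acid | N#CCCC(=O)O | starting material
18 | (R)-4-benzyl-3-(3-cyanopropanoyl)oxazolidin-2-one | N#CCCC(=O)N1[C@H](Cc2ccccc2)COC1=O | intermediate
19 | boron enolate (Z dibutylboron enolate of 18) | N#CC/C=C(\OB(CCCC)CCCC)N1[C@H](Cc2ccccc2)COC1=O | intermediate
20 | aldol adduct: (R)-4-benzyl-3-[(2R,3S)-2-(cyanomethyl)-3-hydroxy-4-(decalin-9-yl)butanoyl]oxazolidin-2-one (decalin as in 14) | C=C1C[C@@H](O)[C@H]2C(C)(C)C[C@H](Cl)C[C@]2(C)[C@H]1C[C@H](O)[C@@H](CC#N)C(=O)N1[C@H](Cc2ccccc2)COC1=O | intermediate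
21 | primary amide (carboxamide from the nitrile of 20) | C=C1C[C@@H](O)[C@H]2C(C)(C)C[C@H](Cl)C[C@]2(C)[C@H]1C[C@H](O)[C@@H](CC(N)=O)C(=O)N1[C@H](Cc2ccccc2)COC1=O | intermediate
22 | haterumaimide F | C=C1C[C@@H](O)[C@H]2C(C)(C)C[C@H](Cl)C[C@]2(C)[C@H]1C[C@H](O)[C@H]1CC(=O)NC1=O | target

## Step count and least certain steps

Total: 12 steps. Longest linear sequence: 11 steps (steps 1–9, 11 and 12) from ketoisophorone 1; step 10 is a one-step branch.

**Step 8 (key step).** Several things can go wrong. The oxy-Cope may pass through a boat or the axial-oxido chair and erode the C9/C10 relay. The hindered alkoxide may fragment by retro-allylation instead of rearranging. Protonation of enolate 12 may occur partly on the β face and lead to cis-fused material. The ene closure may partly follow a stepwise Prins path that scrambles C6 or captures chloride. The alkoxide base may also cause some loss of HCl from ring A if the rearrangement is slow. The two stages can be run as separate operations without changing the chemistry. The fallback replaces kinetic control at C5 and C6 by a ketone funnel. It sets out from aldehyde 13, which is cyclised without stereochemical demand (Me2AlCl or heat) to the mixture of C5/C6 isomers F1. Both hydroxyls of F1 are oxidised with Dess–Martin periodinane, and brief exposure to Et3N equilibrates C5 to the trans-fused keto aldehyde F2, the stable ring fusion of 6-oxo-4,4,10-trimethyldecalins. NaBH4/CeCl3·7H2O at −78 °C then reduces the ketone from the open α face (6β-alcohol) and the aldehyde back to the primary alcohol, returning to 14. The risk of this detour is migration of the 8(17)-alkene into conjugation during the base treatment.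

**Step 6.** The enal is hindered by the gem-dimethyl group and the ring methyl, so addition may be slow and poorly enantioselective, and prolonged reaction invites loss of HCl to the dienal. The fallback sets the carbinol by reduction instead of addition. It sets out from 7: zinc-mediated Barbier propargylation (Zn, propargyl bromide, THF–aq. NH4Cl) gives the carbinol epimer mixture F3; buffered Dess–Martin oxidation gives the ynone F4; reduction with (R)-2-methyl-CBS-oxazaborolidine [(R)-1-methyl-3,3-diphenyltetrahydro-1H,3H-pyrrolo[1,2-c][1,3,2]oxazaborole] and BH3·SMe2 (large cyclohexenyl versus small propargyl group) returns to 8.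

**Step 7.** The alanate may open the epoxide sluggishly or transfer butyl or methyl instead of the alkenyl group. The fallback sets out from alkenylalane 9, which is cross-coupled in the same flask with vinyl bromide (Pd(PPh3)4, ZnCl2) to the diene F5. Hydroboration of the terminal vinyl group with 9-BBN and oxidation with NaBO3·4H2O returns to 11.

**Step 4.** Intramolecular alkylation of enolate 5 by the γ chloride (cyclopropane formation) may compete if sulfonylation of the hindered enolate is slow. The fallback installs chlorine after the enolate chemistry. It sets out from 3: silylation (TBSCl, imidazole) gives silyl ether F6; enolisation and triflation as in step 4 give the silyloxy triflate F7; HF·pyridine gives the hydroxy triflate F8; the Appel reaction (PPh3, CCl4) with inversion returns to 6.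

**Step 12.** The C12 hydroxyl may intercept the platinum-activated nitrile (iminolactone, then lactone), or acyl transfer to the weakly nucleophilic carboxamide may be slow enough for retro-aldol to compete. The fallback removes the participating hydroxyls. It sets out from 20: Et3SiOTf/2,6-lutidine gives the bis(triethylsilyl) ether F9; the same hydration and ring closure give the silylated imide F10; HF·pyridine returns to 22.

## Further compounds

F1 | step 8 | mixture of C5/C6 stereoisomers of decalin diol 14 | C=C1CC(O)C2C(C)(C)C[C@H](Cl)C[C@]2(C)[C@H]1CCO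
F2 | step 8 | trans-fused 6-oxo aldehyde (2α-chloro-4,4,10β-trimethyl-8-methylene-6-oxo-9β-(2-oxoethyl)-trans-decalin) | C=C1CC(=O)[C@H]2C(C)(C)C[C@H](Cl)C[C@]2(C)[C@H]1CC=O
F3 | step 6 | 1-[(R)-4-chloro-2,6,6-trimethylcyclohex-1-en-1-yl]but-3-yn-1-ol, carbinol epimer mixture | CC1=C(C(O)CC#C)C(C)(C)C[C@H](Cl)C1
F4 | step 6 | 1-[(R)-4-chloro-2,6,6-trimethylcyclohex-1-en-1-yl]but-3-yn-1-one | CC1=C(C(=O)CC#C)C(C)(C)C[C@H](Cl)C1
F5 | step 7 | (1S,3E)-1-[(R)-4-chloro-2,6,6-trimethylcyclohex-1-en-1-yl]-3-methylhexa-3,5-dien-1-ol | CC1=C([C@@H](O)C/C(C)=C/C=C)C(C)(C)C[C@H](Cl)C1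
F6 | step 4 | (4S)-4-(tert-butyldimethylsilyloxy)-2,2,6-trimethylcyclohexan-1-one | CC1C(=O)C(C)(C)C[C@@H](O[Si](C)(C)C(C)(C)C)C1
F7 | step 4 | (S)-4-(tert-butyldimethylsilyloxy)-2,6,6-trimethylcyclohex-1-en-1-yl trifluoromethanesulfonate | CC1=C(OS(=O)(=O)C(F)(F)F)C(C)(C)C[C@@H](O[Si](C)(C)C(C)(C)C)C1
F8 | step 4 | (S)-4-hydroxy-2,6,6-trimethylcyclohex-1-en-1-yl trifluoromethanesulfonate | CC1=C(OS(=O)(=O)C(F)(F)F)C(C)(C)C[C@@H](O)C1
F9 | step 12 | bis(triethylsilyl) ether of aldol adduct 20 | C=C1C[C@@H](O[Si](CC)(CC)CC)[C@H]2C(C)(C)C[C@H](Cl)C[C@]2(C)[C@H]1C[C@H](O[Si](CC)(CC)CC)[C@@H](CC#N)C(=O)N1[C@H](Cc2ccccc2)COC1=O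
F10 | step 12 | bis(triethylsilyl) ether of haterumaimide F | C=C1C[C@@H](O[Si](CC)(CC)CC)[C@H]2C(C)(C)C[C@H](Cl)C[C@]2(C)[C@H]1C[C@H](O[Si](CC)(CC)CC)[C@H]1CC(=O)NC1=O
A1 | alternative 1 | (+)-sclareolide | C[C@@]12CC[C@H]3C(C)(C)CCC[C@]3(C)[C@H]1CC(=O)O2
A2 | alternative 1 | 2α-chlorosclareolide | C[C@@]12CC[C@H]3C(C)(C)C[C@H](Cl)C[C@]3(C)[C@H]1CC(=O)O2
A3 | alternative 2 | acyclic chloro trienyl allylsilane (tert-butyldimethylsilyl ether) | C=C(C)C[C@H](Cl)C/C(C)=C/CC/C(C[Si](C)(C)C)=C/CCO[Si](C)(C)C(C)(C)C
A4 | alternative 2 | 2α-chloro-9β-[2-(tert-butyldimethylsilyloxy)ethyl]-4,4,10β-trimethyl-8-methylene-trans-decalin (no C6 oxygen) | C=C1CC[C@H]2C(C)(C)C[C@H](Cl)C[C@]2(C)[C@H]1CCO[Si](C)(C)C(C)(C)C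
A5 | alternative 3 | larixol (labda-8(17),14-diene-6α,13-diol) | C=C1C[C@H](O)[C@H]2C(C)(C)CCC[C@]2(C)[C@H]1CC[C@](C)(O)C=C
A6 | alternative 3 | 6α-hydroxy-14,15-dinorlabd-8(17)-en-13-one | C=C1C[C@H](O)[C@H]2C(C)(C)CCC[C@]2(C)[C@H]1CCC(C)=O
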